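The route rests on closing the β-lactone last, by forming the C8–O bond from an unactivated ring methylene. In ring B the C11 carboxyl on C7 lies cis to one hydrogen of C8, and the other β-methylene, C6, is screened by the quaternary C1′ of ring D held cis to it across C4=C5. A carboxylate-directed palladium C–H lactonisation therefore creates the C8 stereocentre and the fourth ring in one operation. Its substrate is the C8-deoxy bicyclic acid 24, already carrying the butyrate, ring D and the C1, C7 and C9 stereocentres, assembled by Evans alkylation, ring-closing enyne metathesis and an organocatalytic Diels–Alder reaction.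

Key step: step 13

Remark: locants are C10H2O–C1–C2–C3–C4(=C5)–C6–C7(C11)–C8–C9, with C1′ the quaternary carbon of ring D on C4; ring A = C1–C5 and C9, ring B = C5–C9.
Assumption: in step 2 the enantiomer of the carbene ligand that delivers methyl to the enone face leading to the (S)-ketone is used; both enantiomers are accessible and the sense for this substrate is not derived here.

Step 1
Reactants: 1 3-ethoxycyclohex-2-en-1-one; 2 ethynyltrimethylsilane
Product: 5 3-[(trimethylsilyl)ethynyl]cyclohex-2-en-1-one, via lithium acetylide 3 (not isolated), via carbinol adduct 4 (not isolated)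
Conditions: 2, n-BuLi, THF, −78 °C; then 1, −78 → 0 °C; then 1 M HCl, rt
Reagents that add atoms: water, O
Why: Stork–Danheiser sequence, in which 1,2-addition of the acetylide to the vinylogous ester is followed by acid-promoted loss of water and hydrolysis of the enol ether, transposing the carbonyl to give the 3-alkynyl enone.

Step 2
Reactants: 5 3-[(trimethylsilyl)ethynyl]cyclohex-2-en-1-one
Product: 6 (3S)-3-methyl-3-[(trimethylsilyl)ethynyl]cyclohexan-1-one
Conditions: MeMgBr, Cu(OTf)2 (3 mol%), leucinol-derived N-mesityl hydroxyalkyl imidazolinium hexafluorophosphate (4 mol%), Et2O, −10 °C; aq NH4Cl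
Reagents that add atoms: methylmagnesium bromide, C[Mg]Br
Why: Copper-catalysed asymmetric conjugate addition of a Grignard reagent to a cyclic enynone, which is 1,4-selective with carbene–copper catalysts; the chiral carbene ligand differentiates the enone faces and sets the quaternary C1′ as S.

Step 3
Reactants: 6 (3S)-3-methyl-3-[(trimethylsilyl)ethynyl]cyclohexan-1-one
Product: 7 trimethyl{[(1S)-1,3,3-trimethylcyclohexyl]ethynyl}silane
Conditions: Me2Zn, TiCl4, CH2Cl2, −30 °C; then 6, −30 °C → rt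
Reagents that add atoms: dimethyltitanium dichloride (from Me2Zn and TiCl4), C[Ti](C)(Cl)Cl
Why: Reetz geminal dimethylation, in which methyl addition, ionisation of the titanium alkoxide to a tertiary cation and a second methyl transfer replace C=O by CMe2, while the quaternary centre bears no hydrogen and is untouched.

Step 4
Reactants: 7 trimethyl{[(1S)-1,3,3-trimethylcyclohexyl]ethynyl}silane
Product: 9 3-[(1S)-1,3,3-trimethylcyclohexyl]prop-2-yn-1-ol, via lithium acetylide 8 (not isolated)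
Conditions: MeLi·LiBr, THF, 0 °C → rt; then (CH2O)n, −20 °C → rt; aq NH4Cl
Reagents that add atoms: formaldehyde (as paraformaldehyde), C=O
Why: Methyllithium attacks silicon of the alkynylsilane and releases the lithium acetylide, which adds to formaldehyde (carbonyl addition), so the volatile terminal alkyne is never isolated.

Step 5
Reactants: 9 3-[(1S)-1,3,3-trimethylcyclohexyl]prop-2-yn-1-ol
Product: 10 (1S)-1-(3-bromoprop-1-yn-1-yl)-1,3,3-trimethylcyclohexane
Conditions: CBr4, PPh3, CH2Cl2, 0 °C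
Reagents that add atoms: carbon tetrabromide, BrC(Br)(Br)Br
Why: Appel bromination of a primary propargylic alcohol by SN2 displacement of the oxyphosphonium group, with the quaternary carbon at the far alkyne terminus excluding an SN2′ pathway.

Step 6
Reactants: 11 (4R)-4-benzyl-1,3-oxazolidin-2-one; 12 pent-4-enoyl chloride
Product: 13 (4R)-4-benzyl-3-(pent-4-enoyl)-1,3-oxazolidin-2-one
Conditions: Et3N, DMAP (cat.), CH2Cl2, 0 °C → rt
Reagents that add atoms: none
Why: DMAP-catalysed N-acylation of the oxazolidinone by an acid chloride, which creates no stereocentre.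

Step 7
Reactants: 13 (4R)-4-benzyl-3-(pent-4-enoyl)-1,3-oxazolidin-2-one; 10 (1S)-1-(3-bromoprop-1-yn-1-yl)-1,3,3-trimethylcyclohexane
Product: 15 (4R)-4-benzyl-3-[(2S)-2-{3-[(1S)-1,3,3-trimethylcyclohexyl]prop-2-yn-1-yl}pent-4-enoyl]-1,3-oxazolidin-2-one, via sodium Z-enolate 14 (not isolated)
Conditions: NaN(SiMe3)2, THF, −78 °C; then 10, −78 → −40 °C
Reagents that add atoms: none
Why: Evans asymmetric alkylation, in which the chelated Z sodium enolate is alkylated by the propargylic bromide on the face opposite the benzyl group of the (R)-auxiliary, setting C7 as S.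

Step 8
Reactants: 15 (4R)-4-benzyl-3-[(2S)-2-{3-[(1S)-1,3,3-trimethylcyclohexyl]prop-2-yn-1-yl}pent-4-enoyl]-1,3-oxazolidin-2-one
Product: 16 (4R)-4-benzyl-3-[(1S)-3-{1-[(1S)-1,3,3-trimethylcyclohexyl]ethenyl}cyclopent-3-ene-1-carbonyl]-1,3-oxazolidin-2-one
Conditions: second-generation Grubbs catalyst RuCl2(=CHPh)(PCy3)(H2IMes) (10 mol%), ethylene (1 atm), toluene, 80 °C
Reagents that add atoms: none
Why: Ring-closing enyne metathesis in the exo mode, in which the ruthenium alkylidene formed at the terminal alkene adds across the alkyne, closing ring B as the C5=C9 cyclopentene and leaving a methylene on C4, with ethylene sustaining turnover of the hindered vinylcarbene.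

Step 9
Reactants: 16 (4R)-4-benzyl-3-[(1S)-3-{1-[(1S)-1,3,3-trimethylcyclohexyl]ethenyl}cyclopent-3-ene-1-carbonyl]-1,3-oxazolidin-2-one
Product: 18 (1S)-3-{1-[(1S)-1,3,3-trimethylcyclohexyl]ethenyl}cyclopent-3-ene-1-carboxylic acid, via peroxy acid 17 (not isolated)
Conditions: LiOH, H2O2, THF/H2O, 0 °C; then aq Na2SO3; then 1 M HCl
Reagents that add atoms: hydrogen peroxide, OO
Why: Hydroperoxide cleavage of the Evans imide at the exocyclic carbonyl followed by sulfite reduction of the peracid, under conditions that neither enolise C7 nor touch the diene.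

Step 10
Reactants: 18 (1S)-3-{1-[(1S)-1,3,3-trimethylcyclohexyl]ethenyl}cyclopent-3-ene-1-carboxylic acid; 19 acrolein
Product: 20 (2S,3aR,4R)-4-formyl-7-[(1S)-1,3,3-trimethylcyclohexyl]-2,3,3a,4,5,6-hexahydro-1H-indene-2-carboxylic acid
Conditions: (5S)-5-benzyl-2,2,3-trimethylimidazolidin-4-one hydrochloride (20 mol%), CH3CN/H2O (95:5), 0 °C → rt
Reagents that add atoms: none
Why: Iminium-catalysed enantioselective Diels–Alder reaction that builds ring A with C4=C5 in place, the formyl-bearing carbon bonding to C9 as the substitution of the diene dictates, while the benzyl group of the catalyst leaves the Si face of the iminium open and the endo approach converts this into the R configuration at C9 (with a provisional cis C1), overriding the weak bias from C7.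

Step 11
Reactants: 20 (2S,3aR,4R)-4-formyl-7-[(1S)-1,3,3-trimethylcyclohexyl]-2,3,3a,4,5,6-hexahydro-1H-indene-2-carboxylic acid
Product: 22 (2S,3aR,4S)-4-(hydroxymethyl)-7-[(1S)-1,3,3-trimethylcyclohexyl]-2,3,3a,4,5,6-hexahydro-1H-indene-2-carboxylic acid, via trans aldehyde 21 (not isolated)
Conditions: K2CO3, MeOH, rt; then NaBH4, 0 °C; then aq citric acid
Reagents that add atoms: none
Why: Base-mediated epimerisation of the aldehyde α-carbon moves C10 into the thermodynamically preferred equatorial position trans to C8 (C1 becomes S) while C7, α to a carboxylate, is not enolised, and borohydride then reduces only the aldehyde; the preference is expected to be modest, so residual cis alcohol is removed by chromatography.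

Step 12
Reactants: 22 (2S,3aR,4S)-4-(hydroxymethyl)-7-[(1S)-1,3,3-trimethylcyclohexyl]-2,3,3a,4,5,6-hexahydro-1H-indene-2-carboxylic acid
Product: 24 (2S,3aR,4S)-4-[(butanoyloxy)methyl]-7-[(1S)-1,3,3-trimethylcyclohexyl]-2,3,3a,4,5,6-hexahydro-1H-indene-2-carboxylic acid, via mixed anhydride 23 (not isolated)
Conditions: (PrCO)2O, pyridine, DMAP (cat.), CH2Cl2, 0 °C → rt; then THF/aq NaHCO3, rt; then 1 M HCl
Reagents that add atoms: butyric anhydride, CCCC(=O)OC(=O)CCC
Why: DMAP-catalysed esterification of the primary alcohol, after which the mixed anhydride formed at the carboxyl group, far more labile than the ester, is hydrolysed selectively in the aqueous stage.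

Step 13
Reactants: 24 (2S,3aR,4S)-4-[(butanoyloxy)methyl]-7-[(1S)-1,3,3-trimethylcyclohexyl]-2,3,3a,4,5,6-hexahydro-1H-indene-2-carboxylic acid
Product: 25 target
Conditions: Pd(OAc)2 (10 mol%), N-acetyl-β-alanine (20 mol%), CsHCO3 (0.5 equiv), t-BuOOH (70% aq, 2 equiv), (CF3)2CHOH, 60 °C
Reagents that add atoms: none
Why: Proposed new method: the carboxylate of 24 binds divalent palladium and, assisted by the mono-protected amino acid ligand, cleaves the C8–H bond syn to C11 by concerted metalation–deprotonation to give a five-membered palladacycle, which tert-butyl hydroperoxide oxidises to tetravalent palladium before C8–O reductive elimination releases the lactone. The closest known reaction is the palladium-catalysed β-C(sp3)–H lactonisation of free aliphatic acids at methyl groups with peroxide oxidants, and retentive four-ring closure at a ring methylene has an analogue in auxiliary-directed β-lactam formation. The oxetan-2-one closes by direct C–O reductive elimination from the palladacycle, a 4-exo-type closure that must proceed with retention because the tethered carboxylate cannot reach the rear of C8. The new C8 stereocentre is therefore dictated by C7: oxygen enters on the face of C11, cis to H9, and the ring fusion is necessarily cis. The step needs C8 to be chosen over the allylic C6 methylene, over β-hydride loss towards the syn C9–H and over oxidation of C4=C5; the quaternary C1′ of ring D, cis to C6 across C4=C5, blocks palladation at C6, the tetrasubstituted alkene is a poor ligand, and fast oxidation of the palladacycle by the peroxide is relied on to outrun β-hydride loss.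

Compound list
1 | 3-ethoxycyclohex-2-en-1-one | CCOC1=CC(=O)CCC1 | starting material
2 | ethynyltrimethylsilane | C#C[Si](C)(C)C | starting material
3 | lithium (trimethylsilyl)acetylide | [Li]C#C[Si](C)(C)C | intermediate
4 | 3-ethoxy-1-[(trimethylsilyl)ethynyl]cyclohex-2-en-1-ol (racemic, present as its lithium alkoxide) | CCOC1=CC(O)(C#C[Si](C)(C)C)CCC1 | intermediate
5 | 3-[(trimethylsilyl)ethynyl]cyclohex-2-en-1-one | C[Si](C)(C)C#CC1=CC(=O)CCC1 | intermediate
6 | (3S)-3-methyl-3-[(trimethylsilyl)ethynyl]cyclohexan-1-one | C[Si](C)(C)C#C[C@@]1(C)CCCC(=O)C1 | intermediate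
7 | trimethyl{[(1S)-1,3,3-trimethylcyclohexyl]ethynyl}silane | C[Si](C)(C)C#C[C@@]1(C)CCCC(C)(C)C1 | intermediate
8 | lithium [(1S)-1,3,3-trimethylcyclohexyl]acetylide | [Li]C#C[C@@]1(C)CCCC(C)(C)C1 | intermediate
9 | 3-[(1S)-1,3,3-trimethylcyclohexyl]prop-2-yn-1-ol | OCC#C[C@@]1(C)CCCC(C)(C)C1 | intermediate
10 | (1S)-1-(3-bromoprop-1-yn-1-yl)-1,3,3-trimethylcyclohexane | BrCC#C[C@@]1(C)CCCC(C)(C)C1 | intermediate
11 | (4R)-4-benzyl-1,3-oxazolidin-2-one | O=C1N[C@H](Cc2ccccc2)CO1 | starting material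
12 | pent-4-enoyl chloride | C=CCCC(=O)Cl | starting material
13 | (4R)-4-benzyl-3-(pent-4-enoyl)-1,3-oxazolidin-2-one | C=CCCC(=O)N1[C@H](Cc2ccccc2)COC1=O | intermediate
14 | sodium (Z)-enolate of 13 | C=CC/C=C(\[O-])N1[C@H](Cc2ccccc2)COC1=O.[Na+] | intermediate
15 | (4R)-4-benzyl-3-[(2S)-2-{3-[(1S)-1,3,3-trimethylcyclohexyl]prop-2-yn-1-yl}pent-4-enoyl]-1,3-oxazolidin-2-one | C=CC[C@@H](CC#C[C@@]1(C)CCCC(C)(C)C1)C(=O)N2[C@H](Cc3ccccc3)COC2=O | intermediate
16 | (4R)-4-benzyl-3-[(1S)-3-{1-[(1S)-1,3,3-trimethylcyclohexyl]ethenyl}cyclopent-3-ene-1-carbonyl]-1,3-oxazolidin-2-one | C=C([C@@]1(C)CCCC(C)(C)C1)C2=CC[C@@H](C2)C(=O)N3[C@H](Cc4ccccc4)COC3=O | intermediate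
17 | (1S)-3-{1-[(1S)-1,3,3-trimethylcyclohexyl]ethenyl}cyclopent-3-ene-1-carboperoxoic acid | C=C([C@@]1(C)CCCC(C)(C)C1)C2=CC[C@@H](C2)C(=O)OO | intermediate
18 | (1S)-3-{1-[(1S)-1,3,3-trimethylcyclohexyl]ethenyl}cyclopent-3-ene-1-carboxylic acid | C=C([C@@]1(C)CCCC(C)(C)C1)C2=CC[C@@H](C2)C(=O)O | intermediate
19 | acrolein (prop-2-enal) | C=CC=O | starting material
20 | (2S,3aR,4R)-4-formyl-7-[(1S)-1,3,3-trimethylcyclohexyl]-2,3,3a,4,5,6-hexahydro-1H-indene-2-carboxylic acid (C10 cis to C8) | O=C[C@@H]1CCC([C@@]2(C)CCCC(C)(C)C2)=C2C[C@@H](C(=O)O)C[C@@H]21 | intermediate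
21 | (2S,3aR,4S)-4-formyl-7-[(1S)-1,3,3-trimethylcyclohexyl]-2,3,3a,4,5,6-hexahydro-1H-indene-2-carboxylic acid (C10 trans to C8) | O=C[C@H]1CCC([C@@]2(C)CCCC(C)(C)C2)=C2C[C@@H](C(=O)O)C[C@@H]21 | intermediate
22 | (2S,3aR,4S)-4-(hydroxymethyl)-7-[(1S)-1,3,3-trimethylcyclohexyl]-2,3,3a,4,5,6-hexahydro-1H-indene-2-carboxylic acid | OC[C@H]1CCC([C@@]2(C)CCCC(C)(C)C2)=C2C[C@@H](C(=O)O)C[C@@H]21 | intermediate
23 | butanoic (2S,3aR,4S)-4-[(butanoyloxy)methyl]-7-[(1S)-1,3,3-trimethylcyclohexyl]-2,3,3a,4,5,6-hexahydro-1H-indene-2-carboxylic anhydride | CCCC(=O)OC[C@H]1CCC([C@@]2(C)CCCC(C)(C)C2)=C2C[C@@H](C(=O)OC(=O)CCC)C[C@@H]21 | intermediate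
24 | (2S,3aR,4S)-4-[(butanoyloxy)methyl]-7-[(1S)-1,3,3-trimethylcyclohexyl]-2,3,3a,4,5,6-hexahydro-1H-indene-2-carboxylic acid (C8-deoxy acid; 1S,7S,9R,1′S in the locants above) | CCCC(=O)OC[C@H]1CCC([C@@]2(C)CCCC(C)(C)C2)=C2C[C@@H](C(=O)O)C[C@@H]21 | intermediate
25 | target (1S,7R,8S,9R,1′S in the locants above) | CCCC(=O)OC[C@H]1CCC([C@@]2(C)CCCC(C)(C)C2)=C2C[C@H]3C(=O)O[C@H]3[C@@H]21 | target

Total steps: 13. Longest linear sequence: 12 steps (steps 1–5 and 7–13; step 6 is a one-step side branch).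

Steps most likely to fail

Step 13. Palladation may not occur at a secondary C–H of an acid with a tertiary α-carbon, or the palladacycle may lose the syn C9 hydrogen by β-hydride elimination instead of forming the C–O bond, or the peroxide may attack the alkene. The fallback installs the C8 oxygen at the outset by an aldol reaction and closes the lactone by classical carboxyl activation; it sets out from 7 and returns at 25. Compound 7 is converted into acetylide 8 as in step 4 and opened onto oxetane (BF3·OEt2, THF, −78 °C) to give 5-[(1S)-1,3,3-trimethylcyclohexyl]pent-4-yn-1-ol F1. Oxidation (TEMPO, PhI(OAc)2, CH3CN/H2O) gives the pentynoic acid F2, which is coupled with 11 (DCC, DMAP) to the acyl oxazolidinone F3. Its dibutylboron Z-enolate F4 (Bu2BOTf, iPr2NEt, CH2Cl2, −78 °C) adds to acrolein 19 to give the Evans syn aldol F5, which fixes C7 and the C8 oxygen together. The aldol is protected as the silyl ether F6 (TBSOTf, 2,6-lutidine). The operations of steps 8 to 12 then give in turn the diene imide F7, the peroxy acid F8 (not isolated), the diene acid F9, the cis aldehyde F10, the trans aldehyde F11 (not isolated), the hydroxy acid F12, the mixed anhydride F13 (not isolated) and the butyrate F14. In the cycloaddition the allylic silyloxy group on C8 reinforces attack on the required diene face. HF·pyridine frees the cis β-hydroxy acid F15, and benzenesulfonyl chloride in pyridine at 0 °C (carboxyl activation, retention at C8) closes the β-lactone to 25.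

Step 8. Insertion of the alkyne that carries the tertiary ring D carbon into the ruthenium alkylidene may be too slow, so that the catalyst decays or the alkene oligomerises before ring closure. The fallback replaces carbene metathesis by π-acid catalysis and runs from 15 to 16 without any new compound (F0). PtCl2 (5 mol%) in toluene at 80 °C activates the alkyne, the alkene attacks in the 5-exo mode, and the cyclopropyl platinum carbene rearranges by single cleavage to the same 1-vinylcyclopentene 16.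

Step 10. The hindered diene may react too slowly with the iminium ion, or endo and facial control by the catalyst may be incomplete, which would erode the configuration at C9. The fallback uses a stoichiometric auxiliary and a Lewis acid; it sets out from 18 and returns at 22. Allyl bromide and K2CO3 in DMF give the allyl ester F16. Cycloaddition with (4S)-3-acryloyl-4-benzyl-1,3-oxazolidin-2-one and Et2AlCl (CH2Cl2, −78 °C; chelated, endo, auxiliary-controlled) gives the Diels–Alder imide F17. Pd(PPh3)4 and morpholine remove the allyl group to give the imide acid F18. NaOMe in MeOH converts the imide into the cis methyl ester F19 (not isolated) and equilibrates it to the trans methyl ester F20, while the C11 carboxylate protects C7. LiBH4 in THF then reduces the ester beside the carboxylate and delivers 22.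

Further compounds
F1 | step 13 | 5-[(1S)-1,3,3-trimethylcyclohexyl]pent-4-yn-1-ol | OCCCC#C[C@@]1(C)CCCC(C)(C)C1
F2 | step 13 | 5-[(1S)-1,3,3-trimethylcyclohexyl]pent-4-ynoic acid | OC(=O)CCC#C[C@@]1(C)CCCC(C)(C)C1
F3 | step 13 | (4R)-4-benzyl-3-{5-[(1S)-1,3,3-trimethylcyclohexyl]pent-4-ynoyl}-1,3-oxazolidin-2-one | O=C(CCC#C[C@@]1(C)CCCC(C)(C)C1)N2[C@H](Cc3ccccc3)COC2=O
F4 | step 13 | dibutylboron (Z)-enolate of F3 | CCCCB(CCCC)O/C(N1[C@H](Cc2ccccc2)COC1=O)=C\CC#C[C@@]1(C)CCCC(C)(C)C1
F5 | step 13 | (4R)-4-benzyl-3-[(2R,3S)-3-hydroxy-2-{3-[(1S)-1,3,3-trimethylcyclohexyl]prop-2-yn-1-yl}pent-4-enoyl]-1,3-oxazolidin-2-one | C=C[C@H](O)[C@@H](CC#C[C@@]1(C)CCCC(C)(C)C1)C(=O)N2[C@H](Cc3ccccc3)COC2=O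
F6 | step 13 | (4R)-4-benzyl-3-[(2R,3S)-3-[(tert-butyldimethylsilyl)oxy]-2-{3-[(1S)-1,3,3-trimethylcyclohexyl]prop-2-yn-1-yl}pent-4-enoyl]-1,3-oxazolidin-2-one | C=C[C@H](O[Si](C)(C)C(C)(C)C)[C@@H](CC#C[C@@]1(C)CCCC(C)(C)C1)C(=O)N2[C@H](Cc3ccccc3)COC2=O
F7 | step 13 | (4R)-4-benzyl-3-[(1R,2S)-2-[(tert-butyldimethylsilyl)oxy]-4-{1-[(1S)-1,3,3-trimethylcyclohexyl]ethenyl}cyclopent-3-ene-1-carbonyl]-1,3-oxazolidin-2-one | C=C([C@@]1(C)CCCC(C)(C)C1)C2=C[C@H](O[Si](C)(C)C(C)(C)C)[C@@H](C2)C(=O)N3[C@H](Cc4ccccc4)COC3=O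
F8 | step 13 | (1R,2S)-2-[(tert-butyldimethylsilyl)oxy]-4-{1-[(1S)-1,3,3-trimethylcyclohexyl]ethenyl}cyclopent-3-ene-1-carboperoxoic acid | C=C([C@@]1(C)CCCC(C)(C)C1)C2=C[C@H](O[Si](C)(C)C(C)(C)C)[C@@H](C2)C(=O)OO
F9 | step 13 | (1R,2S)-2-[(tert-butyldimethylsilyl)oxy]-4-{1-[(1S)-1,3,3-trimethylcyclohexyl]ethenyl}cyclopent-3-ene-1-carboxylic acid | C=C([C@@]1(C)CCCC(C)(C)C1)C2=C[C@H](O[Si](C)(C)C(C)(C)C)[C@@H](C2)C(=O)O
F10 | step 13 | (2R,3S,3aR,4R)-3-[(tert-butyldimethylsilyl)oxy]-4-formyl-7-[(1S)-1,3,3-trimethylcyclohexyl]-2,3,3a,4,5,6-hexahydro-1H-indene-2-carboxylic acid | O=C[C@@H]1CCC([C@@]2(C)CCCC(C)(C)C2)=C2C[C@@H](C(=O)O)[C@@H](O[Si](C)(C)C(C)(C)C)[C@@H]21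
F11 | step 13 | (2R,3S,3aR,4S)-3-[(tert-butyldimethylsilyl)oxy]-4-formyl-7-[(1S)-1,3,3-trimethylcyclohexyl]-2,3,3a,4,5,6-hexahydro-1H-indene-2-carboxylic acid | O=C[C@H]1CCC([C@@]2(C)CCCC(C)(C)C2)=C2C[C@@H](C(=O)O)[C@@H](O[Si](C)(C)C(C)(C)C)[C@@H]21
F12 | step 13 | (2R,3S,3aR,4S)-3-[(tert-butyldimethylsilyl)oxy]-4-(hydroxymethyl)-7-[(1S)-1,3,3-trimethylcyclohexyl]-2,3,3a,4,5,6-hexahydro-1H-indene-2-carboxylic acid | OC[C@H]1CCC([C@@]2(C)CCCC(C)(C)C2)=C2C[C@@H](C(=O)O)[C@@H](O[Si](C)(C)C(C)(C)C)[C@@H]21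
F13 | step 13 | butanoic (2R,3S,3aR,4S)-4-[(butanoyloxy)methyl]-3-[(tert-butyldimethylsilyl)oxy]-7-[(1S)-1,3,3-trimethylcyclohexyl]-2,3,3a,4,5,6-hexahydro-1H-indene-2-carboxylic anhydride | CCCC(=O)OC[C@H]1CCC([C@@]2(C)CCCC(C)(C)C2)=C2C[C@@H](C(=O)OC(=O)CCC)[C@@H](O[Si](C)(C)C(C)(C)C)[C@@H]21
F14 | step 13 | (2R,3S,3aR,4S)-4-[(butanoyloxy)methyl]-3-[(tert-butyldimethylsilyl)oxy]-7-[(1S)-1,3,3-trimethylcyclohexyl]-2,3,3a,4,5,6-hexahydro-1H-indene-2-carboxylic acid | CCCC(=O)OC[C@H]1CCC([C@@]2(C)CCCC(C)(C)C2)=C2C[C@@H](C(=O)O)[C@@H](O[Si](C)(C)C(C)(C)C)[C@@H]21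
F15 | step 13 | (2R,3S,3aR,4S)-4-[(butanoyloxy)methyl]-3-hydroxy-7-[(1S)-1,3,3-trimethylcyclohexyl]-2,3,3a,4,5,6-hexahydro-1H-indene-2-carboxylic acid | CCCC(=O)OC[C@H]1CCC([C@@]2(C)CCCC(C)(C)C2)=C2C[C@@H](C(=O)O)[C@@H](O)[C@@H]21
F0 | step 8 | none | none
F16 | step 10 | prop-2-en-1-yl (1S)-3-{1-[(1S)-1,3,3-trimethylcyclohexyl]ethenyl}cyclopent-3-ene-1-carboxylate | C=C([C@@]1(C)CCCC(C)(C)C1)C2=CC[C@@H](C2)C(=O)OCC=C
F17 | step 10 | prop-2-en-1-yl (2S,3aR,4R)-4-{[(4S)-4-benzyl-2-oxo-1,3-oxazolidin-3-yl]carbonyl}-7-[(1S)-1,3,3-trimethylcyclohexyl]-2,3,3a,4,5,6-hexahydro-1H-indene-2-carboxylate | O=C([C@@H]1CCC([C@@]2(C)CCCC(C)(C)C2)=C2C[C@@H](C(=O)OCC=C)C[C@@H]21)N3[C@@H](Cc4ccccc4)COC3=O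
F18 | step 10 | (2S,3aR,4R)-4-{[(4S)-4-benzyl-2-oxo-1,3-oxazolidin-3-yl]carbonyl}-7-[(1S)-1,3,3-trimethylcyclohexyl]-2,3,3a,4,5,6-hexahydro-1H-indene-2-carboxylic acid | O=C([C@@H]1CCC([C@@]2(C)CCCC(C)(C)C2)=C2C[C@@H](C(=O)O)C[C@@H]21)N3[C@@H](Cc4ccccc4)COC3=O
F19 | step 10 | (2S,3aR,4R)-4-(methoxycarbonyl)-7-[(1S)-1,3,3-trimethylcyclohexyl]-2,3,3a,4,5,6-hexahydro-1H-indene-2-carboxylic acid | COC(=O)[C@@H]1CCC([C@@]2(C)CCCC(C)(C)C2)=C2C[C@@H](C(=O)O)C[C@@H]21
F20 | step 10 | (2S,3aR,4S)-4-(methoxycarbonyl)-7-[(1S)-1,3,3-trimethylcyclohexyl]-2,3,3a,4,5,6-hexahydro-1H-indene-2-carboxylic acid | COC(=O)[C@H]1CCC([C@@]2(C)CCCC(C)(C)C2)=C2C[C@@H](C(=O)O)C[C@@H]21
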